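**Plan**

1. Retrosynthesis: first the O–Si bond and the propenyl C=C (back to an aldehyde) are cut. Then both bonds that tie the dihydrofuran (ring B) to the benzo ring (ring A), C7a–O1 and C3a–C3, are cut together, giving 4-iodo-3-methoxybenzaldehyde and a cis-aryl/methyl epoxide. The epoxide goes back to a (Z)-propenylarene and 3-hydroxy-4,5-dimethoxybenzaldehyde.
2. Forward: the pendant aryl (ring C) is elaborated to the epoxide in three steps. Ring B is then closed onto ring A in one palladium/norbornene (Catellani-type) operation: ortho C–H alkylation by the epoxide, then ipso C–O coupling. Olefination and desilylation finish.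
3. Enabling feature: in ring A the oxygen-bearing C7a lies between C7 (OMe, blocked) and C3a (H, free), the one-blocked/one-free ortho pattern such an aryl iodide needs. O1–C2–C3 of ring B is an epoxide with one C–O bond opened.
4. Stereochemistry: both centres come from a catalyst-controlled Jacobsen epoxidation of the (Z)-alkene. The annulation is stereospecific (retention at C2, inversion at C3), so the cis-epoxide becomes the trans-(2S,3S) ring. The (E)-alkene comes from a Julia–Kocienski olefination.

Key step: step 4

Assumption: 3-hydroxy-4,5-dimethoxybenzaldehyde, 4-iodo-3-methoxybenzaldehyde and 5-(ethylsulfonyl)-1-phenyl-1H-tetrazole are taken as catalogue compounds.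

**Route**

Step 1
Reactants: 1 3-hydroxy-4,5-dimethoxybenzaldehyde
Product: 2 3,4-dimethoxy-5-{[tri(propan-2-yl)silyl]oxy}benzaldehyde
Conditions: i-Pr3SiCl, imidazole, DMF, rt
Reagents that add atoms: chlorotri(propan-2-yl)silane, CC(C)[Si](Cl)(C(C)C)C(C)C
Why: Standard silyl ether protection of a phenol; the bulky silyl group should withstand the ylide, the peracid, carbonate in NMP and the amide base of later steps and is removed by fluoride without touching the alkene or the benzylic ether.

Step 2
Reactants: 2 3,4-dimethoxy-5-{[tri(propan-2-yl)silyl]oxy}benzaldehyde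
Product: 3 {2,3-dimethoxy-5-[(Z)-prop-1-en-1-yl]phenoxy}tri(propan-2-yl)silane
Conditions: EtPPh3Br, KN(SiMe3)2, THF, −78 °C to rt
Reagents that add atoms: ethyltriphenylphosphonium bromide, CC[P+](c1ccccc1)(c1ccccc1)c1ccccc1.[Br-]
Why: Wittig olefination with a non-stabilised ylide under salt-free potassium-base conditions should give mainly the (Z)-alkene through the kinetically favoured cis-oxaphosphetane.

Step 3
Reactants: 3 {2,3-dimethoxy-5-[(Z)-prop-1-en-1-yl]phenoxy}tri(propan-2-yl)silane
Product: 4 {2,3-dimethoxy-5-[(2R,3S)-3-methyloxiran-2-yl]phenoxy}tri(propan-2-yl)silane (cis-epoxide)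
Conditions: (R,R)-Jacobsen catalyst, [(R,R)-N,N′-bis(3,5-di-tert-butylsalicylidene)-1,2-cyclohexanediaminato]manganese chloride (trivalent manganese, 5 mol %), mCPBA, N-methylmorpholine N-oxide, CH2Cl2, −78 °C; chromatography on Et3N-deactivated silica
Reagents that add atoms: 3-chloroperbenzoic acid (mCPBA), O=C(OO)c1cccc(Cl)c1
Why: Jacobsen–Katsuki epoxidation, for which cis-β-methylstyrenes are the benchmark substrate class: the (R,R) catalyst, the enantiomer of the one that gives (1S,2R)-indene oxide, should deliver oxygen to the face that gives the benzylic-R/methyl-carbon-S cis-epoxide and so sets both stereocentres, while the low temperature and the N-oxide should suppress leakage to the trans-epoxide and residual (E)-alkene from step 2 reacts much more slowly and is left behind.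

Step 4
Reactants: 4 {2,3-dimethoxy-5-[(2R,3S)-3-methyloxiran-2-yl]phenoxy}tri(propan-2-yl)silane, 5 4-iodo-3-methoxybenzaldehyde
Product: 6 (2S,3S)-2-(3,4-dimethoxy-5-{[tri(propan-2-yl)silyl]oxy}phenyl)-7-methoxy-3-methyl-2,3-dihydro-1-benzofuran-5-carbaldehyde (trans)
Conditions: Pd(OAc)2 (10 mol %), XPhos (20 mol %), potassium 5-norbornene-2-carboxylate (0.5 equiv), K2CO3 (2 equiv), NMP, 70 °C, Ar; 4 in 1.5-fold excess, 5 added slowly
Reagents that add atoms: none
Why: Proposed new method: zerovalent palladium inserts into the C–I bond of 5, norbornene carbopalladation and carbonate-assisted C–H palladation at the only free ortho position give the five-membered aryl–norbornyl palladacycle of divalent palladium, which should open epoxide 4 by SN2-type oxidative addition at the methyl-bearing carbon (anti to the C–O bond, inversion) to a tetravalent palladium alkyl, and aryl–alkyl reductive elimination (retention) then forms the C3a–C3 bond. With both ortho positions now substituted, norbornene is expelled by β-carbon elimination and the resulting aryl palladium alkoxide, a six-membered oxapalladacycle of divalent palladium, closes ring B by C(aryl)–O reductive elimination at the former C–I carbon (ring contraction from the six-membered palladacycle to the five-membered oxygen ring, not a Baldwin-type attack), a step that a bulky biaryl phosphine such as XPhos accelerates relative to β-hydride elimination of the secondary alkoxide. The closest known reaction type is the palladium/norbornene annulation of ortho-substituted aryl iodides with terminal epoxides to 2-substituted 2,3-dihydrobenzofurans, together with the inversion established for SN2-type oxidative addition of alkyl halides at this kind of palladacycle; the extension to a cis-1,2-disubstituted aryl/methyl epoxide is the untested part. C2 keeps its C–O bond and hence the spatial arrangement of the epoxide (R there, S in the product only through the change in CIP priorities), while C3 is set by the inversion, so the cis-epoxide maps stereospecifically onto the trans-(2S,3S) ring. The selectivity required is attack at the methyl-bearing and not the benzylic carbon: the bulky palladacycle should prefer the carbon flanked by methyl over that flanked by aryl, the 4-methoxy group of ring C is twisted out of conjugation by its two ortho oxygen substituents so benzylic ionisation is only weakly assisted, and carbonate in NMP without Lewis acid avoids SN1 opening and Meinwald rearrangement. Site selectivity on ring A is secured by the methoxy group next to iodine, which leaves a single ortho C–H and also provides the congestion that drives norbornene extrusion.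

Step 5
Reactants: 6 (2S,3S)-2-(3,4-dimethoxy-5-{[tri(propan-2-yl)silyl]oxy}phenyl)-7-methoxy-3-methyl-2,3-dihydro-1-benzofuran-5-carbaldehyde
Product: 7 {5-[(2S,3S)-7-methoxy-3-methyl-5-[(E)-prop-1-en-1-yl]-2,3-dihydro-1-benzofuran-2-yl]-2,3-dimethoxyphenoxy}tri(propan-2-yl)silane
Conditions: 5-(ethylsulfonyl)-1-phenyl-1H-tetrazole, KN(SiMe3)2, DME, −60 °C to rt
Reagents that add atoms: 5-(ethylsulfonyl)-1-phenyl-1H-tetrazole, CCS(=O)(=O)c1nnnn1-c1ccccc1
Why: Julia–Kocienski olefination of a non-enolisable aromatic aldehyde with a 1-phenyltetrazolyl sulfone should give the (E)-alkene through addition, Smiles rearrangement and loss of SO2 and the tetrazololate, and the two ring stereocentres carry no acidic hydrogen and are not touched.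

Step 6
Reactants: 7 {5-[(2S,3S)-7-methoxy-3-methyl-5-[(E)-prop-1-en-1-yl]-2,3-dihydro-1-benzofuran-2-yl]-2,3-dimethoxyphenoxy}tri(propan-2-yl)silane
Product: 8 5-[(2S,3S)-7-methoxy-3-methyl-5-[(E)-prop-1-en-1-yl]-2,3-dihydro-1-benzofuran-2-yl]-2,3-dimethoxyphenol (target)
Conditions: Bu4NF, AcOH (1:1), THF, 0 °C
Reagents that add atoms: none
Why: Fluoride-induced cleavage of the aryl silyl ether (Si–F bond formation), buffered with acetic acid so that no free phenoxide is exposed; the alkene, the aryl methyl ethers and the trans-dihydrobenzofuran are inert.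

**Compound list**

1 | 3-hydroxy-4,5-dimethoxybenzaldehyde | O=Cc1cc(O)c(OC)c(OC)c1 | starting material
2 | 3,4-dimethoxy-5-{[tri(propan-2-yl)silyl]oxy}benzaldehyde | O=Cc1cc(O[Si](C(C)C)(C(C)C)C(C)C)c(OC)c(OC)c1 | intermediate
3 | {2,3-dimethoxy-5-[(Z)-prop-1-en-1-yl]phenoxy}tri(propan-2-yl)silane | C/C=C\c1cc(O[Si](C(C)C)(C(C)C)C(C)C)c(OC)c(OC)c1 | intermediate
4 | {2,3-dimethoxy-5-[(2R,3S)-3-methyloxiran-2-yl]phenoxy}tri(propan-2-yl)silane | C[C@@H]1O[C@@H]1c1cc(O[Si](C(C)C)(C(C)C)C(C)C)c(OC)c(OC)c1 | intermediate
5 | 4-iodo-3-methoxybenzaldehyde | O=Cc1ccc(I)c(OC)c1 | starting material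
6 | (2S,3S)-2-(3,4-dimethoxy-5-{[tri(propan-2-yl)silyl]oxy}phenyl)-7-methoxy-3-methyl-2,3-dihydro-1-benzofuran-5-carbaldehyde | O=Cc1cc(OC)c2c(c1)[C@H](C)[C@@H](c1cc(O[Si](C(C)C)(C(C)C)C(C)C)c(OC)c(OC)c1)O2 | intermediate
7 | {5-[(2S,3S)-7-methoxy-3-methyl-5-[(E)-prop-1-en-1-yl]-2,3-dihydro-1-benzofuran-2-yl]-2,3-dimethoxyphenoxy}tri(propan-2-yl)silane | C/C=C/c1cc(OC)c2c(c1)[C@H](C)[C@@H](c1cc(O[Si](C(C)C)(C(C)C)C(C)C)c(OC)c(OC)c1)O2 | intermediate
8 | 5-[(2S,3S)-7-methoxy-3-methyl-5-[(E)-prop-1-en-1-yl]-2,3-dihydro-1-benzofuran-2-yl]-2,3-dimethoxyphenol | C/C=C/c1cc(OC)c2c(c1)[C@H](C)[C@@H](c1cc(O)c(OC)c(OC)c1)O2 | target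

**Step count and risks**

Total step count: 6. Longest linear sequence: 6 steps (1 → 2 → 3 → 4 → 6 → 7 → 8); 5 is purchased.

Steps most likely to fail:

Step 4 (proposed new method). The palladacycle may fail to open the hindered internal epoxide, so that biaryl formation from a second molecule of 5 takes over. Ring opening may occur at the benzylic carbon and give the regioisomeric ring. The electron-rich epoxide may rearrange to a carbonyl compound before it is captured. The palladium alkoxide may undergo β-hydride elimination instead of C–O bond formation. The fallback uses known chemistry, sets out from 2 and comes back at 6. Julia–Kocienski olefination of 2 with the sulfone and base of step 5 should give {2,3-dimethoxy-5-[(E)-prop-1-en-1-yl]phenoxy}tri(propan-2-yl)silane F1. A Heck-type oxyarylation of F1 with commercial 4-hydroxy-3-iodo-5-methoxybenzaldehyde (Pd(OAc)2, Ag2CO3, acetone, reflux) follows: the aryl group adds to the methyl-bearing alkene carbon and the phenoxide captures the benzylic palladium. This should give the trans-dihydrobenzofuran as the racemate, that is 6 together with (2R,3R)-2-(3,4-dimethoxy-5-{[tri(propan-2-yl)silyl]oxy}phenyl)-7-methoxy-3-methyl-2,3-dihydro-1-benzofuran-5-carbaldehyde F2. Preparative chromatography on a chiral stationary phase would remove F2 and deliver 6. This approach forms C3a–C3 and O1–C2 instead, gives up the stereospecific transfer from the epoxide and costs half of the material.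

Step 3. Oxygen transfer may leak to the trans-epoxide through the stepwise radical pathway, enantioselection may be incomplete, and the electron-rich epoxide may open or rearrange under traces of acid during isolation. The fallback sets out from 3 and comes back at 4, and takes the absolute configuration from a separation instead of a catalyst. Stereospecific, neutral epoxidation of 3 with dimethyldioxirane (acetone, 0 °C) should give the cis-epoxide as the racemate, that is 4 together with {2,3-dimethoxy-5-[(2S,3R)-3-methyloxiran-2-yl]phenoxy}tri(propan-2-yl)silane F3. Preparative supercritical-fluid chromatography on an immobilised polysaccharide chiral phase would then give 4.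

Step 2. Z-selectivity may be insufficient with an aromatic aldehyde; the (E)-alkene wastes material and, if epoxidised, would lead to the cis-ring diastereomer. The fallback sets out from 2 and comes back at 3, and fixes the geometry by syn addition of hydrogen to an alkyne. Corey–Fuchs reaction of 2 (CBr4, PPh3, CH2Cl2, 0 °C) should give [5-(2,2-dibromoethenyl)-2,3-dimethoxyphenoxy]tri(propan-2-yl)silane F4. Treatment with n-BuLi (2.2 equiv, THF, −78 °C) and then MeI should give [2,3-dimethoxy-5-(prop-1-yn-1-yl)phenoxy]tri(propan-2-yl)silane F5. Semi-hydrogenation (H2, Pd on CaCO3 poisoned with Pb(OAc)2, quinoline, EtOAc) should give 3.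

**Further compounds**

F1 | step 4 | {2,3-dimethoxy-5-[(E)-prop-1-en-1-yl]phenoxy}tri(propan-2-yl)silane | C/C=C/c1cc(O[Si](C(C)C)(C(C)C)C(C)C)c(OC)c(OC)c1
F2 | step 4 | (2R,3R)-2-(3,4-dimethoxy-5-{[tri(propan-2-yl)silyl]oxy}phenyl)-7-methoxy-3-methyl-2,3-dihydro-1-benzofuran-5-carbaldehyde | O=Cc1cc(OC)c2c(c1)[C@@H](C)[C@H](c1cc(O[Si](C(C)C)(C(C)C)C(C)C)c(OC)c(OC)c1)O2
F3 | step 3 | {2,3-dimethoxy-5-[(2S,3R)-3-methyloxiran-2-yl]phenoxy}tri(propan-2-yl)silane | C[C@H]1O[C@H]1c1cc(O[Si](C(C)C)(C(C)C)C(C)C)c(OC)c(OC)c1
F4 | step 2 | [5-(2,2-dibromoethenyl)-2,3-dimethoxyphenoxy]tri(propan-2-yl)silane | BrC(Br)=Cc1cc(O[Si](C(C)C)(C(C)C)C(C)C)c(OC)c(OC)c1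
F5 | step 2 | [2,3-dimethoxy-5-(prop-1-yn-1-yl)phenoxy]tri(propan-2-yl)silane | CC#Cc1cc(O[Si](C(C)C)(C(C)C)C(C)C)c(OC)c(OC)c1
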